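## Retrosynthetic overview

1. Target 16 comes from methyl ester 15, and 15 from the 4-(hydroxymethyl) dioxane 13. The C4 methyl passes through the key step one oxidation level higher (CHO, reduced in the same flask) and is returned to CH3 by iodide reduction.
2. Key disconnection: the 1,2-dioxane is cut across the ring at O1–C6 and C3–C4. This gives an O–O–C triad (α-methoxy hydroperoxide 11) and a C4–C5–C6 triad (cyclopropanecarbaldehyde 9), joined at the fully substituted C6.
3. Enabling feature: C6 is a fully substituted, cation-stabilising ring carbon and C4 carries a one-carbon branch. With that branch as CHO, C4–C5–C6 is a strained donor–acceptor cyclopropane; the peroxide oxygen opens its C4–C6 bond at C6 with inversion, and the enamine left at C4 closes on C3.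
4. Aldehyde 9 comes from asymmetric cyclopropanation of (E)-allylic alcohol 7, 7 from carboalumination of alkyne 5, and 5 from aldehyde 4. Aldehyde 4 comes from (R)-citronellal 1 (its C3 becomes the side-chain methine, its C1 becomes C6) and 7-phenylhept-1-ene 2 by cross-metathesis and hydrogenation.
5. Ring order: the temporary cyclopropane (step 5), then the 1,2-dioxane (step 8), in which the cyclopropane is consumed.

Key step: step 8

Assumption: 1, 2, 10 and all named reagents are purchased; 11 is used freshly prepared because α-alkoxy hydroperoxides are labile.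

## Route

Step 1
Reactants: 1 (R)-citronellal [(3R)-3,7-dimethyloct-6-enal]; 2 7-phenylhept-1-ene
Product: 3 (3R,6E)-3-methyl-12-phenyldodec-6-enal (E isomer expected to predominate; geometry is irrelevant)
Conditions: 2 (3 equiv), second-generation Grubbs catalyst RuCl2(=CHPh)(PCy3)(H2IMes) (5 mol %), CH2Cl2, 40 °C
Reagents that add atoms: none
Why: Olefin cross-metathesis exchanges the isopropylidene terminus of the prenyl-type alkene for the terminal alkene of 2 (in excess) with loss of volatile isobutene; the aldehyde and the stereocentre are not involved.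

Step 2
Reactants: 3 (3R,6E)-3-methyl-12-phenyldodec-6-enal
Product: 4 (3R)-3-methyl-12-phenyldodecanal
Conditions: H2 (1 atm), 5% Pd/C, EtOAc, rt
Reagents that add atoms: none
Why: Heterogeneous catalytic hydrogenation saturates the disubstituted alkene under conditions that leave the aldehyde and the benzene ring intact.

Step 3
Reactants: 4 (3R)-3-methyl-12-phenyldodecanal
Product: 5 (4R)-4-methyl-13-phenyltridec-1-yne
Conditions: dimethyl (1-diazo-2-oxopropyl)phosphonate, K2CO3, MeOH, 0 °C to rt
Reagents that add atoms: dimethyl (1-diazo-2-oxopropyl)phosphonate, CC(=O)C(=[N+]=[N-])P(=O)(OC)OC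
Why: Seyferth–Gilbert homologation in the Ohira–Bestmann variant converts the aldehyde into the terminal alkyne; the stereocentre is β to the carbonyl and cannot epimerise.

Step 4
Reactants: 5 (4R)-4-methyl-13-phenyltridec-1-yne
Product: 7 (2E,5R)-3,5-dimethyl-14-phenyltetradec-2-en-1-ol, via alkenylalane 6 (not isolated)
Conditions: AlMe3 (2.5 equiv), Cp2ZrCl2 (20 mol %), CH2Cl2, 0 °C to rt; then n-BuLi, (CH2O)n, THF, −30 °C to rt; aq. HCl
Reagents that add atoms: trimethylaluminium, C[Al](C)C; paraformaldehyde (as formaldehyde), C=O
Why: Negishi zirconium-catalysed carboalumination adds CH3 and Al syn across the alkyne with CH3 on the internal carbon, and the alanate is hydroxymethylated with retention, which fixes the (E) geometry (CH3 cis to CH2OH).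

Step 5
Reactants: 7 (2E,5R)-3,5-dimethyl-14-phenyltetradec-2-en-1-ol
Product: 8 [(1S,2S)-2-methyl-2-[(2R)-2-methyl-11-phenylundecyl]cyclopropyl]methanol
Conditions: Zn(CH2I)2·DME (2.2 equiv, from Et2Zn, CH2I2, DME), (4R,5R)-2-butyl-N,N,N',N'-tetramethyl-1,3,2-dioxaborolane-4,5-dicarboxamide (1.2 equiv), CH2Cl2, −10 °C to rt; aq. NH4Cl, then aq. KOH wash
Reagents that add atoms: diiodomethane, ICI
Why: Charette asymmetric Simmons–Smith cyclopropanation: the zinc alkoxide bound to the (R,R)-dioxaborolane delivers CH2 stereospecifically (CH2OH and CH3 stay cis) to the alkene face known for geraniol-type allylic alcohols, setting both ring carbons as (S).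

Step 6
Reactants: 8 [(1S,2S)-2-methyl-2-[(2R)-2-methyl-11-phenylundecyl]cyclopropyl]methanol
Product: 9 (1S,2S)-2-methyl-2-[(2R)-2-methyl-11-phenylundecyl]cyclopropane-1-carbaldehyde
Conditions: PhI(OAc)2 (1.1 equiv), TEMPO (10 mol %), CH2Cl2, rt
Reagents that add atoms: none
Why: Oxoammonium (TEMPO/PhI(OAc)2) oxidation stops at the aldehyde and leaves the cyclopropane untouched; the configuration of the formyl-bearing carbon does not matter because that carbon becomes trigonal in step 8.

Step 7
Reactants: 10 dimethyl (3E)-hex-3-enedioate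
Product: 11 methyl 3-hydroperoxy-3-methoxypropanoate (racemic)
Conditions: O3, CH2Cl2/MeOH (4:1), −78 °C; N2 purge; cold concentration, rapid chromatography, used at once
Reagents that add atoms: ozone, [O-][O+]=O; methanol, CO
Why: Criegee ozonolysis in methanol traps the carbonyl oxide from the symmetrical alkene as the α-methoxy hydroperoxide; its stereocentre is irrelevant because it is ionised in step 8.

Step 8
Reactants: 9 (1S,2S)-2-methyl-2-[(2R)-2-methyl-11-phenylundecyl]cyclopropane-1-carbaldehyde; 11 methyl 3-hydroperoxy-3-methoxypropanoate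
Product: 13 methyl 2-[(3S,4R,6R)-4-(hydroxymethyl)-6-methyl-6-[(2R)-2-methyl-11-phenylundecyl]-1,2-dioxan-3-yl]acetate, via dioxane aldehyde 12 (not isolated)
Conditions: 11 (2 equiv), (R)-2-[diphenyl(trimethylsilyloxy)methyl]pyrrolidine (20 mol %), CF3CO2H (20 mol %), CHCl3, −20 to 0 °C; then NaBH4, MeOH, −20 °C
Reagents that add atoms: none
Why: Proposed new method: a formal [3+3] annulation by an iminium–enamine relay, in which the amine condenses with 9 to a cyclopropyl iminium ion, the hydroperoxide oxygen of 11 opens the ring bond between the formyl-bearing and the fully substituted carbon at the latter (homo-conjugate addition, O1–C6 bond), the resulting C4 enamine attacks the peroxycarbenium ion formed from the α-methoxy peroxide by acid-promoted loss of methanol (C3–C4 bond), and hydrolysis releases β-peroxy aldehyde 12, which is reduced at once because it could epimerise at C4 or eliminate the peroxide. The closest known reaction types are the Lewis-acid [3+3] annulation of donor–acceptor cyclopropanes with nitrones (heteroatom attack at the donor carbon, then C–C closure at the acceptor carbon), the amine-catalysed 1,3-difunctionalisation of cyclopropanecarbaldehydes by iminium opening and enamine capture, and the addition of enol-type nucleophiles to peroxycarbenium ions. The 1,2-dioxane closes in a 6-(enolexo)-endo-trig mode, the exocyclic enamine adding to the endocyclic C=O+ bond. C6 is set by stereospecific backside (invertive) substitution at the (S)-configured cyclopropane carbon; C4 is set by the catalyst, whose diphenyl(silyloxy)methyl group shields one face of the (E)-enamine and overrides the negligible CH3/CH2R bias of C6; C3 is expected to follow from a chair transition state with the enamine equatorial and the peroxycarbenium ion in its syn (Z) geometry (the alkylated counterpart of the favoured syn carbonyl oxide), which places CH2CO2CH3 axial and cis to the C4 substituent. The step needs cleavage of the more substituted cyclopropane bond rather than the bond to the ring CH2, secured by the tertiary cation-stabilising carbon aligned with the iminium π* orbital, and C–C closure rather than enamine attack on a peroxide oxygen, secured because that would need a four-membered transition state whereas closure at C3 is six-membered.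

Step 9
Reactants: 13 methyl 2-[(3S,4R,6R)-4-(hydroxymethyl)-6-methyl-6-[(2R)-2-methyl-11-phenylundecyl]-1,2-dioxan-3-yl]acetate
Product: 14 methyl 2-[(3S,4S,6R)-4-(iodomethyl)-6-methyl-6-[(2R)-2-methyl-11-phenylundecyl]-1,2-dioxan-3-yl]acetate
Conditions: I2, PPh3 (premixed), imidazole, CH2Cl2, 0 °C
Reagents that add atoms: iodine, II
Why: Appel-type iodination of the primary alcohol should be much faster than any reaction of the phosphine with the hindered dialkyl peroxide, and it removes the hydroxyl before it can lactonise onto the cis ester arm.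

Step 10
Reactants: 14 methyl 2-[(3S,4S,6R)-4-(iodomethyl)-6-methyl-6-[(2R)-2-methyl-11-phenylundecyl]-1,2-dioxan-3-yl]acetate
Product: 15 methyl 2-[(3S,4S,6R)-4,6-dimethyl-6-[(2R)-2-methyl-11-phenylundecyl]-1,2-dioxan-3-yl]acetate
Conditions: Bu3SnH (1.5 equiv), Et3B (0.2 equiv), air, toluene, 0 °C to rt
Reagents that add atoms: none
Why: Radical chain dehalogenation: iodine abstraction and hydrogen transfer to the primary radical should outpace attack of tin radicals on the hindered O–O bond, and the ring geometry does not allow backside attack of the exocyclic radical on a peroxide oxygen; no stereocentre is touched.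

Step 11
Reactants: 15 methyl 2-[(3S,4S,6R)-4,6-dimethyl-6-[(2R)-2-methyl-11-phenylundecyl]-1,2-dioxan-3-yl]acetate
Product: 16 2-[(3S,4S,6R)-4,6-dimethyl-6-[(2R)-2-methyl-11-phenylundecyl]-1,2-dioxan-3-yl]acetic acid
Conditions: LiOH·H2O, THF/H2O (3:1), 0 °C to rt; then 1 M HCl to pH 3
Reagents that add atoms: lithium hydroxide, [Li+].[OH-]
Why: Acyl-oxygen saponification of the methyl ester at low temperature; the cyclic dialkyl peroxide has no hydrogen on C6 and should tolerate cold hydroxide without Kornblum–DeLaMare cleavage or retro-oxa-Michael opening.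

## Compound list

1 | (R)-citronellal, (3R)-3,7-dimethyloct-6-enal | C[C@H](CCC=C(C)C)CC=O | starting material
2 | 7-phenylhept-1-ene | C=CCCCCCc1ccccc1 | starting material
3 | (3R,6E)-3-methyl-12-phenyldodec-6-enal | C[C@H](CC/C=C/CCCCCc1ccccc1)CC=O | intermediate
4 | (3R)-3-methyl-12-phenyldodecanal | C[C@H](CCCCCCCCCc1ccccc1)CC=O | intermediate
5 | (4R)-4-methyl-13-phenyltridec-1-yne | C[C@H](CCCCCCCCCc1ccccc1)CC#C | intermediate
6 | [(1E,4R)-2,4-dimethyl-13-phenyltridec-1-en-1-yl]dimethylalane | C[C@H](CCCCCCCCCc1ccccc1)C/C(C)=C/[Al](C)C | intermediate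
7 | (2E,5R)-3,5-dimethyl-14-phenyltetradec-2-en-1-ol | C[C@H](CCCCCCCCCc1ccccc1)C/C(C)=C/CO | intermediate
8 | [(1S,2S)-2-methyl-2-[(2R)-2-methyl-11-phenylundecyl]cyclopropyl]methanol | C[C@H](CCCCCCCCCc1ccccc1)C[C@@]1(C)C[C@@H]1CO | intermediate
9 | (1S,2S)-2-methyl-2-[(2R)-2-methyl-11-phenylundecyl]cyclopropane-1-carbaldehyde | C[C@H](CCCCCCCCCc1ccccc1)C[C@@]1(C)C[C@@H]1C=O | intermediate
10 | dimethyl (3E)-hex-3-enedioate | COC(=O)C/C=C/CC(=O)OC | starting material
11 | methyl 3-hydroperoxy-3-methoxypropanoate (racemic) | COC(OO)CC(=O)OC | intermediate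
12 | methyl 2-[(3S,4S,6R)-4-formyl-6-methyl-6-[(2R)-2-methyl-11-phenylundecyl]-1,2-dioxan-3-yl]acetate | C[C@H](CCCCCCCCCc1ccccc1)C[C@]1(C)C[C@H](C=O)[C@H](CC(=O)OC)OO1 | intermediate
13 | methyl 2-[(3S,4R,6R)-4-(hydroxymethyl)-6-methyl-6-[(2R)-2-methyl-11-phenylundecyl]-1,2-dioxan-3-yl]acetate | C[C@H](CCCCCCCCCc1ccccc1)C[C@]1(C)C[C@H](CO)[C@H](CC(=O)OC)OO1 | intermediate
14 | methyl 2-[(3S,4S,6R)-4-(iodomethyl)-6-methyl-6-[(2R)-2-methyl-11-phenylundecyl]-1,2-dioxan-3-yl]acetate | C[C@H](CCCCCCCCCc1ccccc1)C[C@]1(C)C[C@H](CI)[C@H](CC(=O)OC)OO1 | intermediate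
15 | methyl 2-[(3S,4S,6R)-4,6-dimethyl-6-[(2R)-2-methyl-11-phenylundecyl]-1,2-dioxan-3-yl]acetate | C[C@H](CCCCCCCCCc1ccccc1)C[C@]1(C)C[C@H](C)[C@H](CC(=O)OC)OO1 | intermediate
16 | 2-[(3S,4S,6R)-4,6-dimethyl-6-[(2R)-2-methyl-11-phenylundecyl]-1,2-dioxan-3-yl]acetic acid | C[C@H](CCCCCCCCCc1ccccc1)C[C@]1(C)C[C@H](C)[C@H](CC(=O)O)OO1 | target

## Step count and risks

Total step count: 11. Longest linear sequence: 10 (steps 1–6 and 8–11; step 7 prepares the second fragment).

**Risk 1 – step 8.** The hydroperoxide may fail to open the cyclopropyl iminium ion at the hindered quaternary carbon. The opening may become ionised enough to erode stereochemical fidelity at C6. Closure may run through the anti peroxycarbenium geometry and give the 3,4-trans ring. The β-peroxy aldehyde may eliminate the peroxide before it is reduced. The fallback builds the ring stepwise by known chemistry; it sets out from alkyne 5 and comes back at ester 15. Bromoboration of 5 with B-bromo-9-borabicyclo[3.3.1]nonane and protodeboronation with acetic acid would give the 2-bromoalkene F1. Negishi coupling (Pd(PPh3)4, THF) with the zinc homoenolate F2, made from purchased methyl (R)-3-bromo-2-methylpropanoate and zinc dust, would give the methylidene ester F3, which already carries the C4 stereocentre. Reduction with i-Bu2AlH at −78 °C would give the aldehyde F4, and Wittig reaction with Ph3P=CHCO2CH3 the (E)-dienoate F5. Mukaiyama–Isayama hydroperoxysilylation (Co(acac)2, O2, Et3SiH) of the 1,1-disubstituted alkene would give the tertiary silyl peroxide F6 as both C6 epimers. Desilylation (Bu4NF, AcOH) and amine-promoted intramolecular oxa-Michael addition (Et2NH, CF3CH2OH) would then close the dioxane to 15 together with its diastereomers, to be separated by chromatography.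

**Risk 2 – step 10.** Tin radicals may cleave the O–O bond reductively, or the primary radical may rearrange onto a peroxide oxygen, during dehalogenation; one step earlier the phosphine may attack the peroxide. The fallback avoids halide and tin; it sets out from alcohol 13 and comes back at ester 15. Re-oxidation of 13 (TEMPO, PhI(OAc)2) would return aldehyde 12. Condensation with 4-methylbenzenesulfonohydrazide would give the tosylhydrazone F7. Reduction with catecholborane followed by NaOAc·3H2O, with loss of nitrogen and sulfinate, would give 15 directly.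

**Risk 3 – step 1.** Self-metathesis of 2 may outcompete productive cross-metathesis with the slowly reacting trisubstituted alkene, and the alkene may isomerise. The fallback uses ozonolysis and a Wittig reaction instead; it sets out from 1 and comes back at aldehyde 4. Acetalisation of 1 (HC(OCH3)3, TsOH, MeOH) would give the dimethyl acetal F8, and ozonolysis (O3, then Me2S) the acetal aldehyde F9. The phosphonium salt F10, from purchased (6-bromohexyl)benzene and PPh3, would be deprotonated with NaN(SiMe3)2 to the ylide F11. Wittig reaction of F11 with F9 would give the (Z)-alkene acetal F12, and hydrogenation (H2, Pd/C) the saturated acetal F13. Aqueous acid hydrolysis of F13 would give 4.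

## Further compounds

F1 | step 8 | (4R)-2-bromo-4-methyl-13-phenyltridec-1-ene | C[C@H](CCCCCCCCCc1ccccc1)CC(Br)=C
F2 | step 8 | bromo[(2R)-3-methoxy-2-methyl-3-oxopropyl]zinc | Br[Zn]C[C@H](C)C(=O)OC
F3 | step 8 | methyl (2S,6R)-2,6-dimethyl-4-methylidene-15-phenylpentadecanoate | C[C@H](CCCCCCCCCc1ccccc1)CC(=C)C[C@H](C)C(=O)OC
F4 | step 8 | (2S,6R)-2,6-dimethyl-4-methylidene-15-phenylpentadecanal | C[C@H](CCCCCCCCCc1ccccc1)CC(=C)C[C@H](C)C=O
F5 | step 8 | methyl (2E,4S,8R)-4,8-dimethyl-6-methylidene-17-phenylheptadec-2-enoate | C[C@H](CCCCCCCCCc1ccccc1)CC(=C)C[C@H](C)/C=C/C(=O)OC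
F6 | step 8 | methyl (2E,4S,8R)-4,6,8-trimethyl-17-phenyl-6-[(triethylsilyl)peroxy]heptadec-2-enoate (both C6 epimers) | C[C@H](CCCCCCCCCc1ccccc1)CC(C)(OO[Si](CC)(CC)CC)C[C@H](C)/C=C/C(=O)OC
F7 | step 10 | methyl 2-[(3S,4R,6R)-6-methyl-4-[(E)-[2-(4-methylbenzenesulfonyl)hydrazinylidene]methyl]-6-[(2R)-2-methyl-11-phenylundecyl]-1,2-dioxan-3-yl]acetate | C[C@H](CCCCCCCCCc1ccccc1)C[C@]1(C)C[C@H](/C=N/NS(=O)(=O)c2ccc(C)cc2)[C@H](CC(=O)OC)OO1
F8 | step 1 | (6R)-8,8-dimethoxy-2,6-dimethyloct-2-ene | C[C@H](CCC=C(C)C)CC(OC)OC
F9 | step 1 | (4R)-6,6-dimethoxy-4-methylhexanal | C[C@H](CCC=O)CC(OC)OC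
F10 | step 1 | triphenyl(6-phenylhexyl)phosphonium bromide | [Br-].c1ccc(cc1)CCCCCC[P+](c1ccccc1)(c1ccccc1)c1ccccc1
F11 | step 1 | triphenyl(6-phenylhexylidene)phosphorane | c1ccc(cc1)CCCCCC=P(c1ccccc1)(c1ccccc1)c1ccccc1
F12 | step 1 | [(6Z,10R)-12,12-dimethoxy-10-methyldodec-6-en-1-yl]benzene | C[C@H](CC/C=C\CCCCCc1ccccc1)CC(OC)OC
F13 | step 1 | [(10R)-12,12-dimethoxy-10-methyldodecyl]benzene | C[C@H](CCCCCCCCCc1ccccc1)CC(OC)OC
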